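Compound numbers used below are those of the steps and of the compound list; the target is 19.

## Analysis of the target

The target 19 is a flavonol: a 4H-chromen-4-one (ring A fused to the γ-pyrone ring C) with a 4-hydroxyphenyl group (ring B) at C2, an enolic hydroxyl at C3, phenolic hydroxyls at C5 and C7, and a 3-hydroxy-3-methylbutyl chain at C6. It has no stereocentre and no stereogenic double bond, so the problem is one of regiochemistry and functional-group compatibility. Ring A is substituted everywhere except C8, and its three oxygens (O1, O5, O7) sit in a 1,3,5-pattern whose carbon positions are otherwise alike. The chain must lie between O5 and O7 and not between O7 and O1, and a ring closure onto an aryl ketone with two free ortho hydroxyls would give both the 6-alkyl and the 8-alkyl flavonol. The sensitive groups are the tertiary alcohol, which ionises in strong acid and would then lose water or be trapped by a free 5-OH or 7-OH as a dimethylchroman, and the electron-rich polyphenol with its 3-hydroxy-4-pyranone unit, which is oxidised easily in basic, aerobic media; acid may therefore act only while O5 and O7 are capped, and the last step must be neutral. The plan rests on C2: it is a single sp2 carbon bonded only to O1, C3 and C1' of ring B, and in the ring-opened 1,3-diketone it is an ordinary ketone carbonyl. A carbon at that oxidation level, flanked by an aryl group and an enolisable carbon, can be carbon monoxide inserted between a ring B aryl iodide and the C3 enolate of a ring A ketone that already carries O3.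

## Retrosynthetic reasoning

**19 to 18.** The four O–H bonds at O3, O5, O7 and O4' are traced back to benzyl ethers in 18. Benzyl is chosen because it survives alkyllithiums, amide bases and warm dilute acid, and because all four come off together under neutral hydrogenolysis, which leaves the tertiary alcohol and the pyrone untouched.

**18 to 16.** Ring C is opened at the O1–C2 bond, giving the 2-benzyloxy-1,3-diketone 16, in which O1 is a methoxymethyl (MOM) ether and the chain alcohol a triethylsilyl (TES) ether. This bond is cut because it forms by a simple cyclodehydration. Since O5 is benzylated and O1 carries the only acid-labile aryl ether, acid liberates a single phenol (hydroxy diketone 17) and closure can only give the 6-alkyl isomer. The forward step must remove the MOM and TES groups and dehydrate the hemiketal without ionising the tertiary alcohol.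

**16 to 12, 13 and 14.** The two bonds to C2 that remain, C2–C3 and C2–C1', are cut together. C2 becomes carbon monoxide 14, ring B becomes the aryl iodide 13, and C3 with O3 attached becomes the α-carbon of ketone 12. Cutting here rather than at C2–C3 alone avoids a separate aroyl electrophile and its oxygen-acylation problem, and brings ring B in as a simple iodide. The forward reaction must acylate the enolate of 12 at carbon, and 12 must offer no free O–H to the acylpalladium intermediate.

**12 to 8 and 10.** The C4–C4a bond is cut to an aryllithium 11 and the Weinreb amide 10, which is made from acid chloride 9. In 8 the only two ring hydrogens are related by the mirror plane and each lies between the MOM ether and a benzyloxy group, so directed metalation has one possible site. Lewis-acid acylation is avoided because it would endanger the benzyl ethers.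

**8 to 5 by way of 7 and 6.** This is an exchange of protecting groups at O1. The chain has to be placed by a lithiation between the two benzyloxy groups, and a MOM ether would steer the base to its own ortho positions. O1 is therefore first a bulky, weakly coordinating triisopropylsilyl (TIPS) ether (in 5), which is replaced by MOM (in 7) once the chain is in place. The TES ether in 8 removes the acidic O–H of the tertiary alcohol before the two base-mediated C–C bond formations.

**5 to 2 and 3; 2 to 1.** The C6–CH2 bond of the chain is cut to aryllithium 4 and 2,2-dimethyloxetane 3. Attack at the unsubstituted ring carbon of 3 delivers all five chain carbons and the tertiary hydroxyl in one step. Silyl ether 2 comes from the mirror-symmetric phenol 1, so the lithiation site between the benzyloxy groups is unique and becomes C6.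

## Alternatives that were turned down

Alternative 1: copper-mediated closure of the O1–C8a bond.
- Disconnection: the O1–C8a bond instead of O1–C2. Ring A would come from 1,3-bis(benzyloxy)-5-bromobenzene A1, which has the same mirror plane as 1; the bromine of A1 marks the future C8a.
- Forward key step: after prenylation between the benzyloxy groups, acylation next to bromine and C-aroylation, the bromo diketone A2 would be closed with CuI, 1,10-phenanthroline and K2CO3. The enolate oxygen on the ring B side displaces bromide (intramolecular Ullmann-type O-arylation) to give the tetrabenzyl 6-prenyl flavonol A3. Hydration of the prenyl alkene and hydrogenolysis would follow.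
- In favour: the closure needs no acid, so the tertiary alcohol is never exposed to acid; no protecting group has to be exchanged at O1; only the six-membered closure is geometrically possible. On these points it is as strong as or stronger than the chosen plan.
- Against: A2 is itself a 2-benzyloxy-1,3-diketone, so the carbon-versus-oxygen acylation problem is only moved, and ring B and C2 then enter in a separate aroylation. The bromine carried over from A1 rules out alkyllithium bases on ring A, because halogen–lithium exchange would outrun deprotonation. The chain and the acyl group would then have to be placed by electrophilic substitution on a ring whose three free positions are all activated, so symmetry no longer guarantees one isomer. The closure must displace a bromide on an electron-rich, ortho-substituted arene with a hindered, delocalised enolate. The prenyl alkene needs a Markovnikov hydration before hydrogenolysis, since hydrogen would otherwise saturate it.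
- Comparison: the step count is no lower and the regiochemical certainty is less. The chosen plan offers instead two lithiations whose sites are fixed by symmetry, a chain that arrives already hydrated, and one step that both makes the diketone and attaches ring B.

Alternative 2: intramolecular benzoin closure of the C3–C4 bond.
- Disconnection: the C3–C4 bond. The dialdehyde A4 has the ring A formyl group at C4a and an α-aryl-α-aryloxy acetaldehyde hung from O1.
- Forward key step: a triazolium-derived N-heterocyclic carbene with DBU would convert A4 into the 3-hydroxyflavanone A5, with two new stereocentres at C2 and C3 formed as a mixture.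
- In favour: no metal and no toxic gas are needed, the tertiary alcohol can stay free, and O3 arrives unprotected. On operational simplicity it is stronger than the chosen plan.
- Against: to give A5 the carbene must add to the ring A aldehyde of A4, which is flanked by two ortho oxygens and is the more hindered and less electrophilic of the two. The aliphatic aldehyde is the likelier acyl-anion donor; that leads to the regioisomeric acyloin, with the hydroxyl at C4 and the ketone at C3, or its Breslow intermediate expels the α-aryloxy group and cleaves the O1–C2 bond. A5 is also one oxidation level too low, so a dehydrogenation across C2–C3 is still needed and the two stereocentres are made only to be destroyed. Building A4 requires O-alkylation of a hindered phenol and redox adjustment on both carbonyls.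
- Comparison: the chosen plan has a single carbonyl pronucleophile, so this chemoselectivity question does not arise, and CO delivers C2 at the final oxidation level.

Alternative 3: Danheiser benzannulation of ring A onto a γ-pyrone.
- Disconnection: three bonds of ring A, C5–C6, C7–C8 and C4a–C5.
- Forward key step: irradiation of the pyranonyl diazoketone A6 triggers a Wolff rearrangement to a ketene conjugated with the pyrone C=C bond. Cycloaddition of that ketene with the siloxyalkyne A7, four-electron ring opening and six-electron ring closure would give A8, with 5-OH free, O7 silylated and the silylated chain at C6.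
- In favour: it is the most convergent of the four plans. The position of the chain is set by the polarity of the ynol ether A7 (its chain-bearing carbon bonds to the ketene carbon that becomes C5), not by symmetry and a protecting-group exchange. On regiocontrol by mechanism it is stronger than the chosen plan.
- Against: both partners need multi-step syntheses. A6 requires a trisubstituted γ-pyrone carrying aryl, benzyloxy and a carboxyl-derived diazoketone, made with a hazardous diazoalkane; A7 is a sensitive silyl ynol ether. The 2-aryl-γ-pyrone chromophore of A6 and of the product A8 absorbs where the diazoketone does, so pyrone photorearrangement and product photolysis compete with the Wolff step. The end game needs both fluoride and hydrogenolysis.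
- Comparison: the overall count is clearly higher. The chosen plan starts from a purchased arene that already carries all three ring A oxygens and uses no diazo or photochemical step.

Key step: step 8

Remark on the chemistry: CO is assumed to be supplied at about one atmosphere; diketone 16 is handled as a racemic, partly enolised mixture, since its one stereocentre disappears in step 9.

## Route

Step 1
Reactants: 1 3,5-bis(benzyloxy)phenol
Product: 2 [3,5-bis(benzyloxy)phenoxy]triisopropylsilane
Conditions: iPr3SiCl, imidazole, DMF, rt
Reagents that add atoms: chlorotriisopropylsilane, CC(C)[Si](Cl)(C(C)C)C(C)C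
Why: Standard silylation of a phenol; the bulky, weakly coordinating silyl ether masks the future O1 and keeps the base of step 2 away from its two ortho positions.

Step 2
Reactants: 2 [3,5-bis(benzyloxy)phenoxy]triisopropylsilane; 3 2,2-dimethyloxetane
Product: 5 4-[2,6-bis(benzyloxy)-4-(triisopropylsilyloxy)phenyl]-2-methylbutan-2-ol, via aryllithium 4 (not isolated)
Conditions: n-BuLi (1.05 equiv), THF, 0 °C; then 3, BF3·OEt2, −78 °C; aq NaHCO3
Reagents that add atoms: none
Why: Directed ortho-metalation at the carbon flanked by the two benzyloxy groups, then Lewis-acid-assisted SN2 opening of the oxetane at its unsubstituted O–CH2 carbon, which installs the whole chain with its tertiary alcohol; the mirror plane of 2 makes the lithiation site unique, and it becomes C6.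

Step 3
Reactants: 5 4-[2,6-bis(benzyloxy)-4-(triisopropylsilyloxy)phenyl]-2-methylbutan-2-ol
Product: 6 3,5-bis(benzyloxy)-4-(3-hydroxy-3-methylbutyl)phenol
Conditions: Bu4NF, AcOH, THF, 0 °C
Reagents that add atoms: none
Why: Fluoride cleavage of an aryl silyl ether; the acetic acid buffer protonates the electron-rich phenoxide as it forms and limits its oxidation.

Step 4
Reactants: 6 3,5-bis(benzyloxy)-4-(3-hydroxy-3-methylbutyl)phenol
Product: 7 4-[2,6-bis(benzyloxy)-4-(methoxymethoxy)phenyl]-2-methylbutan-2-ol
Conditions: MOMCl (1.1 equiv), K2CO3, acetone, rt
Reagents that add atoms: chloromethyl methyl ether, COCCl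
Why: Williamson-type O-alkylation of the phenoxide; carbonate does not deprotonate the tertiary alcohol, so only the phenol is etherified.

Step 5
Reactants: 7 4-[2,6-bis(benzyloxy)-4-(methoxymethoxy)phenyl]-2-methylbutan-2-ol
Product: 8 ({4-[2,6-bis(benzyloxy)-4-(methoxymethoxy)phenyl]-2-methylbutan-2-yl}oxy)triethylsilane
Conditions: Et3SiOTf (1.3 equiv), 2,6-lutidine, CH2Cl2, −78 → −20 °C
Reagents that add atoms: triethylsilyl trifluoromethanesulfonate, CC[Si](CC)(CC)OS(=O)(=O)C(F)(F)F
Why: Silyl triflate silylation of a hindered tertiary alcohol; at low temperature the aryl MOM acetal should be left alone, and the TES ether removes the acidic O–H before the base steps and later falls off in the same acid as the MOM group.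

Step 6
Reactants: 9 benzyloxyacetyl chloride
Product: 10 2-(benzyloxy)-N-methoxy-N-methylacetamide
Conditions: MeNHOMe·HCl, Et3N, CH2Cl2, 0 °C → rt
Reagents that add atoms: N,O-dimethylhydroxylamine hydrochloride, CNOC.Cl
Why: Acylation of the amine by an acid chloride gives the Weinreb amide.

Step 7
Reactants: 8 ({4-[2,6-bis(benzyloxy)-4-(methoxymethoxy)phenyl]-2-methylbutan-2-yl}oxy)triethylsilane; 10 2-(benzyloxy)-N-methoxy-N-methylacetamide
Product: 12 2-(benzyloxy)-1-[2,4-bis(benzyloxy)-6-(methoxymethoxy)-3-(3-methyl-3-triethylsilyloxybutyl)phenyl]ethan-1-one, via aryllithium 11 (not isolated)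
Conditions: n-BuLi, TMEDA, THF, 0 °C; then 10, −78 → 0 °C; aq NH4Cl
Reagents that add atoms: none
Why: Directed ortho-metalation next to the MOM ether (the two ring hydrogens of 8 are equivalent and each lies between the MOM and a benzyloxy group), then Weinreb ketone synthesis; the chelated tetrahedral adduct collapses only on work-up, so the reaction stops at the ketone.

Step 8
Reactants: 12 2-(benzyloxy)-1-[2,4-bis(benzyloxy)-6-(methoxymethoxy)-3-(3-methyl-3-triethylsilyloxybutyl)phenyl]ethan-1-one; 13 1-(benzyloxy)-4-iodobenzene; 14 carbon monoxide
Product: 16 2-(benzyloxy)-1-[2,4-bis(benzyloxy)-6-(methoxymethoxy)-3-(3-methyl-3-triethylsilyloxybutyl)phenyl]-3-[4-(benzyloxy)phenyl]propane-1,3-dione, via sodium enolate 15 (not isolated)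
Conditions: NaN(SiMe3)2 (1.05 equiv), THF, 0 °C; then 13 (1.5 equiv), Pd(dba)2 (5 mol%), Xantphos (6 mol%), CO (1 atm), THF–dioxane, 70 °C, second equiv NaN(SiMe3)2 added slowly; aq NH4Cl
Reagents that add atoms: none
Why: Palladium-catalysed carbonylative α-arylation of a ketone: zerovalent palladium inserts into the C–I bond of 13, migratory insertion of CO gives a Xantphos-bound aroyl complex of divalent palladium (C2–C1' is made here), enolate 15 replaces iodide, and C–C reductive elimination forms C2–C3. The closest known reaction type is the three-component coupling of aryl iodides, CO and ketone enolates to 1,3-diketones; 12 differs only in its α-benzyloxy group and its doubly ortho-substituted aryl group. No ring closes, and the only new stereocentre, the CH(OBn) carbon between the two carbonyls, is enolisable, forms as a racemate and disappears in step 9. The step needs acylation at carbon rather than oxygen and carbonylative rather than direct arylation: CO insertion into the aryl–palladium bond is fast at one atmosphere, the wide bite angle of Xantphos favours the acyl complex and speeds reductive elimination, and the unhindered secondary α-carbon of 15 can bind palladium. Any enol ester formed through oxygen is itself an acyl donor towards remaining enolate, and the diketone, far more acidic than 12, is deprotonated at once, so it is the thermodynamic sink and is protected from a second acylation. Feeding the second equivalent of amide base slowly keeps its concentration low, so that it regenerates 15 from 12 and does not intercept the aroyl complex as an amide. The MOM ether at O1 and the TES ether on the chain remove the two O–H groups that could otherwise be aroylated.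

Step 9
Reactants: 16 2-(benzyloxy)-1-[2,4-bis(benzyloxy)-6-(methoxymethoxy)-3-(3-methyl-3-triethylsilyloxybutyl)phenyl]-3-[4-(benzyloxy)phenyl]propane-1,3-dione
Product: 18 3,5,7-tris(benzyloxy)-2-[4-(benzyloxy)phenyl]-6-(3-hydroxy-3-methylbutyl)-4H-chromen-4-one, via hydroxy diketone 17 (not isolated)
Conditions: HCl (ca. 1 M), MeOH–THF, 50 °C
Reagents that add atoms: none
Why: Acid methanolysis removes the MOM acetal and the TES ether; the single free phenol of 17 adds to the ring B ketone (6-exo-trig) and the hemiketal loses water to the aromatic γ-pyrone, the classical cyclodehydration of an o-hydroxyaryl 1,3-diketone. O5 stays benzylated, so closure on that side is impossible and the chain remains at C6.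

Step 10
Reactants: 18 3,5,7-tris(benzyloxy)-2-[4-(benzyloxy)phenyl]-6-(3-hydroxy-3-methylbutyl)-4H-chromen-4-one
Product: 19 3,5,7-trihydroxy-6-(3-hydroxy-3-methylbutyl)-2-(4-hydroxyphenyl)-4H-chromen-4-one
Conditions: H2 (1 atm), Pd/C, THF–MeOH, rt
Reagents that add atoms: none
Why: Hydrogenolysis of four benzyl ethers under neutral conditions; the tertiary alcohol and the tetrasubstituted C2=C3 bond of the pyrone are not expected to react.

## Compound list

1 | 3,5-bis(benzyloxy)phenol | Oc1cc(OCc2ccccc2)cc(OCc2ccccc2)c1 | starting material
2 | [3,5-bis(benzyloxy)phenoxy]triisopropylsilane | CC(C)[Si](Oc1cc(OCc2ccccc2)cc(OCc2ccccc2)c1)(C(C)C)C(C)C | intermediate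
3 | 2,2-dimethyloxetane | CC1(C)CCO1 | starting material
4 | [2,6-bis(benzyloxy)-4-(triisopropylsilyloxy)phenyl]lithium | [Li]c1c(OCc2ccccc2)cc(O[Si](C(C)C)(C(C)C)C(C)C)cc1OCc1ccccc1 | intermediate (not isolated)
5 | 4-[2,6-bis(benzyloxy)-4-(triisopropylsilyloxy)phenyl]-2-methylbutan-2-ol | CC(C)(O)CCc1c(OCc2ccccc2)cc(O[Si](C(C)C)(C(C)C)C(C)C)cc1OCc1ccccc1 | intermediate
6 | 3,5-bis(benzyloxy)-4-(3-hydroxy-3-methylbutyl)phenol | CC(C)(O)CCc1c(OCc2ccccc2)cc(O)cc1OCc1ccccc1 | intermediate
7 | 4-[2,6-bis(benzyloxy)-4-(methoxymethoxy)phenyl]-2-methylbutan-2-ol | CC(C)(O)CCc1c(OCc2ccccc2)cc(OCOC)cc1OCc1ccccc1 | intermediate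
8 | ({4-[2,6-bis(benzyloxy)-4-(methoxymethoxy)phenyl]-2-methylbutan-2-yl}oxy)triethylsilane | CC[Si](CC)(CC)OC(C)(C)CCc1c(OCc2ccccc2)cc(OCOC)cc1OCc1ccccc1 | intermediate
9 | benzyloxyacetyl chloride | O=C(Cl)COCc1ccccc1 | starting material
10 | 2-(benzyloxy)-N-methoxy-N-methylacetamide | CON(C)C(=O)COCc1ccccc1 | intermediate
11 | [2,4-bis(benzyloxy)-6-(methoxymethoxy)-3-(3-methyl-3-triethylsilyloxybutyl)phenyl]lithium | [Li]c1c(OCOC)cc(OCc2ccccc2)c(CCC(C)(C)O[Si](CC)(CC)CC)c1OCc1ccccc1 | intermediate (not isolated)
12 | 2-(benzyloxy)-1-[2,4-bis(benzyloxy)-6-(methoxymethoxy)-3-(3-methyl-3-triethylsilyloxybutyl)phenyl]ethan-1-one | CC(C)(O[Si](CC)(CC)CC)CCc1c(OCc2ccccc2)cc(OCOC)c(C(=O)COCc2ccccc2)c1OCc1ccccc1 | intermediate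
13 | 1-(benzyloxy)-4-iodobenzene | Ic1ccc(OCc2ccccc2)cc1 | starting material
14 | carbon monoxide | [C-]#[O+] | starting material
15 | sodium (Z)-2-(benzyloxy)-1-[2,4-bis(benzyloxy)-6-(methoxymethoxy)-3-(3-methyl-3-triethylsilyloxybutyl)phenyl]ethen-1-olate (chelated Z geometry expected) | [Na+].[O-]/C(=C\OCc1ccccc1)c1c(OCOC)cc(OCc2ccccc2)c(CCC(C)(C)O[Si](CC)(CC)CC)c1OCc1ccccc1 | intermediate (not isolated)
16 | 2-(benzyloxy)-1-[2,4-bis(benzyloxy)-6-(methoxymethoxy)-3-(3-methyl-3-triethylsilyloxybutyl)phenyl]-3-[4-(benzyloxy)phenyl]propane-1,3-dione (racemic, enolisable) | CC(C)(O[Si](CC)(CC)CC)CCc1c(OCc2ccccc2)cc(OCOC)c(C(=O)C(OCc2ccccc2)C(=O)c2ccc(OCc3ccccc3)cc2)c1OCc1ccccc1 | intermediate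
17 | 2-(benzyloxy)-1-[2,4-bis(benzyloxy)-6-hydroxy-3-(3-hydroxy-3-methylbutyl)phenyl]-3-[4-(benzyloxy)phenyl]propane-1,3-dione (racemic, enolisable) | CC(C)(O)CCc1c(OCc2ccccc2)cc(O)c(C(=O)C(OCc2ccccc2)C(=O)c2ccc(OCc3ccccc3)cc2)c1OCc1ccccc1 | intermediate (not isolated)
18 | 3,5,7-tris(benzyloxy)-2-[4-(benzyloxy)phenyl]-6-(3-hydroxy-3-methylbutyl)-4H-chromen-4-one | CC(C)(O)CCc1c(OCc2ccccc2)cc2oc(-c3ccc(OCc4ccccc4)cc3)c(OCc3ccccc3)c(=O)c2c1OCc1ccccc1 | intermediate
19 | 3,5,7-trihydroxy-6-(3-hydroxy-3-methylbutyl)-2-(4-hydroxyphenyl)-4H-chromen-4-one | CC(C)(O)CCc1c(O)cc2oc(-c3ccc(O)cc3)c(O)c(=O)c2c1O | target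

## Step count and least certain steps

Total: 10 steps. Longest linear sequence: 9 steps (1 to 19 through steps 1–5 and 7–10); step 6 is a one-step side branch.

**Step 8 (key step).**
- What may go wrong: acylation of the enolate at oxygen, or capture of the aroyl–palladium complex by the amide base, can outrun C–C reductive elimination, because the enolate of a doubly ortho-substituted aryl ketone is hindered and binds palladium slowly. Prolonged heating of the α-benzyloxy enolate may also start a Wittig-type 1,2-shift of the benzyl group.
- Fallback: it sets out from 12 and returns at 17, using the Baker–Venkataraman rearrangement, which makes the acyl transfer intramolecular. Dilute HCl in methanol at room temperature removes the MOM and TES groups of 12 to give 2-(benzyloxy)-1-[2,4-bis(benzyloxy)-6-hydroxy-3-(3-hydroxy-3-methylbutyl)phenyl]ethan-1-one F1. The phenol alone is esterified with 4-(benzyloxy)benzoyl chloride in pyridine to give 3,5-bis(benzyloxy)-2-[(benzyloxy)acetyl]-4-(3-hydroxy-3-methylbutyl)phenyl 4-(benzyloxy)benzoate F2. KOtBu in THF then moves the aroyl group from oxygen to the enolate carbon through a six-membered transition state, giving 17, which is cyclised to 18 under the conditions of step 9.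

**Step 2.**
- What may go wrong: deprotonation at a benzylic O–CH2 position can compete with ring lithiation. The BF3-bound 2,2-dimethyloxetane can ionise at its tertiary C–O bond and be lost before the hindered aryllithium attacks.
- Fallback: it sets out from 2 (through 4) and returns at 5. Aryllithium 4 is allylated with prenyl bromide in the presence of catalytic CuBr·SMe2 to give [3,5-bis(benzyloxy)-4-(3-methylbut-2-en-1-yl)phenoxy]triisopropylsilane F3. Mukaiyama hydration (Co(acac)2, PhSiH3, O2, THF) adds water in the Markovnikov sense to the trisubstituted alkene and should give 5.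

**Step 7.**
- What may go wrong: metalation may occur partly at a benzylic ether position instead of on the ring, or the hindered aryllithium may act as a base towards the α-CH2 of amide 10 and return 8.
- Fallback: it sets out from 8 and returns at 11, and so at 12. N-bromosuccinimide in acetonitrile brominates one of the two equivalent ring positions to give ({4-[2,6-bis(benzyloxy)-3-bromo-4-(methoxymethoxy)phenyl]-2-methylbutan-2-yl}oxy)triethylsilane F4. Bromine–lithium exchange with n-BuLi at −78 °C, which is faster than any deprotonation, then gives 11 for the reaction with 10.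

**Step 9.**
- What may go wrong: the acid strength and temperature needed for the dehydration may ionise the free tertiary alcohol (loss of water or methyl ether formation). The peri 5-O-benzyl group may also be lost early, after which the chain cation could be trapped by O5.
- Fallback: it sets out from 16 and returns at 18, keeping the chain silylated until the ring is closed and avoiding protic acid. Me3SiOTf with 2,2'-bipyridyl in CH2Cl2 at 0 °C, then water, cleaves only the aryl MOM ether to give 2-(benzyloxy)-1-[2,4-bis(benzyloxy)-6-hydroxy-3-(3-methyl-3-triethylsilyloxybutyl)phenyl]-3-[4-(benzyloxy)phenyl]propane-1,3-dione F5. Catalytic pyridinium p-toluenesulfonate in dry toluene over molecular sieves dehydrates it to 3,5,7-tris(benzyloxy)-2-[4-(benzyloxy)phenyl]-6-(3-methyl-3-triethylsilyloxybutyl)-4H-chromen-4-one F6. Bu4NF in THF then removes the TES group to give 18.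

## Further compounds

F1 | step 8 | 2-(benzyloxy)-1-[2,4-bis(benzyloxy)-6-hydroxy-3-(3-hydroxy-3-methylbutyl)phenyl]ethan-1-one | CC(C)(O)CCc1c(OCc2ccccc2)cc(O)c(C(=O)COCc2ccccc2)c1OCc1ccccc1
F2 | step 8 | 3,5-bis(benzyloxy)-2-[(benzyloxy)acetyl]-4-(3-hydroxy-3-methylbutyl)phenyl 4-(benzyloxy)benzoate | CC(C)(O)CCc1c(OCc2ccccc2)cc(OC(=O)c2ccc(OCc3ccccc3)cc2)c(C(=O)COCc2ccccc2)c1OCc1ccccc1
F3 | step 2 | [3,5-bis(benzyloxy)-4-(3-methylbut-2-en-1-yl)phenoxy]triisopropylsilane | CC(C)=CCc1c(OCc2ccccc2)cc(O[Si](C(C)C)(C(C)C)C(C)C)cc1OCc1ccccc1
F4 | step 7 | ({4-[2,6-bis(benzyloxy)-3-bromo-4-(methoxymethoxy)phenyl]-2-methylbutan-2-yl}oxy)triethylsilane | CC[Si](CC)(CC)OC(C)(C)CCc1c(OCc2ccccc2)cc(OCOC)c(Br)c1OCc1ccccc1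
F5 | step 9 | 2-(benzyloxy)-1-[2,4-bis(benzyloxy)-6-hydroxy-3-(3-methyl-3-triethylsilyloxybutyl)phenyl]-3-[4-(benzyloxy)phenyl]propane-1,3-dione | CC[Si](CC)(CC)OC(C)(C)CCc1c(OCc2ccccc2)cc(O)c(C(=O)C(OCc2ccccc2)C(=O)c2ccc(OCc3ccccc3)cc2)c1OCc1ccccc1
F6 | step 9 | 3,5,7-tris(benzyloxy)-2-[4-(benzyloxy)phenyl]-6-(3-methyl-3-triethylsilyloxybutyl)-4H-chromen-4-one | CC[Si](CC)(CC)OC(C)(C)CCc1c(OCc2ccccc2)cc2oc(-c3ccc(OCc4ccccc4)cc3)c(OCc3ccccc3)c(=O)c2c1OCc1ccccc1
A1 | alternative 1 | 1,3-bis(benzyloxy)-5-bromobenzene | Brc1cc(OCc2ccccc2)cc(OCc2ccccc2)c1
A2 | alternative 1 | 2-(benzyloxy)-1-[2,4-bis(benzyloxy)-6-bromo-3-(3-methylbut-2-en-1-yl)phenyl]-3-[4-(benzyloxy)phenyl]propane-1,3-dione | CC(C)=CCc1c(OCc2ccccc2)cc(Br)c(C(=O)C(OCc2ccccc2)C(=O)c2ccc(OCc3ccccc3)cc2)c1OCc1ccccc1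
A3 | alternative 1 | 3,5,7-tris(benzyloxy)-2-[4-(benzyloxy)phenyl]-6-(3-methylbut-2-en-1-yl)-4H-chromen-4-one | CC(C)=CCc1c(OCc2ccccc2)cc2oc(-c3ccc(OCc4ccccc4)cc3)c(OCc3ccccc3)c(=O)c2c1OCc1ccccc1
A4 | alternative 2 | 2-[3,5-bis(benzyloxy)-2-formyl-4-(3-hydroxy-3-methylbutyl)phenoxy]-2-[4-(benzyloxy)phenyl]acetaldehyde (racemic) | CC(C)(O)CCc1c(OCc2ccccc2)cc(OC(C=O)c2ccc(OCc3ccccc3)cc2)c(C=O)c1OCc1ccccc1
A5 | alternative 2 | 5,7-bis(benzyloxy)-2-[4-(benzyloxy)phenyl]-3-hydroxy-6-(3-hydroxy-3-methylbutyl)-2,3-dihydro-4H-chromen-4-one (racemic, mixture of diastereomers) | CC(C)(O)CCc1c(OCc2ccccc2)cc2OC(c3ccc(OCc4ccccc4)cc3)C(O)C(=O)c2c1OCc1ccccc1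
A6 | alternative 3 | 5-(benzyloxy)-6-[4-(benzyloxy)phenyl]-2-(diazoacetyl)-4H-pyran-4-one | [N-]=[N+]=CC(=O)c1cc(=O)c(OCc2ccccc2)c(-c2ccc(OCc3ccccc3)cc2)o1
A7 | alternative 3 | triethyl{[2-methyl-6-(triisopropylsilyloxy)hex-5-yn-2-yl]oxy}silane | CC[Si](CC)(CC)OC(C)(C)CCC#CO[Si](C(C)C)(C(C)C)C(C)C
A8 | alternative 3 | 3-(benzyloxy)-2-[4-(benzyloxy)phenyl]-5-hydroxy-6-(3-methyl-3-triethylsilyloxybutyl)-7-(triisopropylsilyloxy)-4H-chromen-4-one | CC[Si](CC)(CC)OC(C)(C)CCc1c(O[Si](C(C)C)(C(C)C)C(C)C)cc2oc(-c3ccc(OCc4ccccc4)cc3)c(OCc3ccccc3)c(=O)c2c1O
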